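**Retrosynthetic overview**

- The oxane ring (O, C9–C13; atoms numbered C1–C15 along the pentadec‑1‑yne chain) is locally mirror‑symmetric: C8 and C14 sit cis on C9/C13, the bromides on C10/C12 are cis to each other and trans to them, C11 is CH2, and C8 and C14 are single carbons. Tying C8 to C14 turns this ring into a meso 8‑oxabicyclo[3.2.1]oct‑6‑ene.
- Key disconnection: that bicycle is furan (O, C9, C8, C14, C13) plus a 1,3‑dioxygenated oxyallyl cation (C10–C11–C12). One [4+3] cycloaddition makes C9–C10 and C12–C13, the oxane ring and the relative configuration at C9, C10, C12, C13 (C10/C12 as C–O, later inverted to C–Br).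
- The C8=C14 bond is opened by asymmetric ring‑opening cross‑metathesis with an enantiopure vinyl oxolane (C1–C7; ring O/C3–C6). This desymmetrizes the meso core, joins the halves as C7=C8 and delivers C15.
- Last ring: Shi epoxidation of C7=C8 and 5‑exo opening by the C4 hydroxyl close the 2,5‑dioxabicyclo[2.2.1]heptane (O/C4–C7); the C8, C10 and C12 alcohols then become the three bromides by SN2 inversion.
- Ring order: oxane (as oxabicycle, step 3), oxolane O/C3–C6 (step 10), oxolane O/C4–C7 (step 13).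

Key step: step 3

Remarks on the chemistry: (S)‑2‑ethenyloxirane is taken as a commercial starting material. The matched enantiomer of the chiral ruthenium carbene complex for the ring‑opening step cannot be predicted with confidence; a trial shows which one leads to 17.

**Route**

Step 1
Reactants: 1 1,3‑bis(benzyloxy)propan‑2‑one
Product: 3 1,1,3‑tris(benzyloxy)propan‑2‑one, via 1‑chloro‑1,3‑bis(benzyloxy)propan‑2‑one 2 (not isolated)
Conditions: SO2Cl2 (1.0 equiv), CH2Cl2, 0 °C; then BnOH, i‑Pr2NEt, 0 °C → rt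
Reagents that add atoms: sulfuryl chloride, O=S(=O)(Cl)Cl (chlorine of 2 only); benzyl alcohol, OCc1ccccc1
Why: α‑chlorination of the ketone through its enol (both enolizable positions are equivalent CH2OBn groups) gives an α‑chloro ether that is solvolysed by benzyl alcohol through the oxocarbenium ion (acetal formation from an α‑halo ether); the transient stereocenter of 2 disappears in 3.

Step 2
Reactants: 3 1,1,3‑tris(benzyloxy)propan‑2‑one
Product: 4 (Z)‑{[1,3,3‑tris(benzyloxy)prop‑1‑en‑2‑yl]oxy}triethylsilane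
Conditions: Et3SiOTf, Et3N, CH2Cl2, 0 °C
Reagents that add atoms: triethylsilyl trifluoromethanesulfonate, CC[Si](CC)(CC)OS(=O)(=O)C(F)(F)F
Why: soft enolization and O‑silylation (silyl enol ether formation) should go toward the CH2OBn side because the acetal methine is hindered, with the Z geometry usual for α‑alkoxy ketones; either geometry would ionize to the same cation in step 3.

Step 3
Reactants: 4 (Z)‑{[1,3,3‑tris(benzyloxy)prop‑1‑en‑2‑yl]oxy}triethylsilane; 5 furan
Product: 7 meso‑(1R,2S,4R,5S)‑2,4‑bis(benzyloxy)‑8‑oxabicyclo[3.2.1]oct‑6‑en‑3‑one (both benzyloxy groups cis to the C6=C7 bridge), via W‑shaped bis(benzyloxy)siloxyallyl cation 6 (not isolated)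
Conditions: Me3SiOTf (10 mol%), 5 (10 equiv), CH2Cl2, −78 → −40 °C; Et3N quench
Reagents that add atoms: none
Why: Me3SiOTf ionizes the acetal of 4 to the W‑shaped 1,3‑bis(benzyloxy)‑2‑(triethylsilyloxy)allyl cation 6, a 2π three‑carbon unit that adds across C2 and C5 of furan in a [4+3] cycloaddition (concerted, or furan attack followed by closure of the enol silane onto the furanyl oxocarbenium ion), and the silyl group is passed to the next acetal so that the Lewis acid turns over. The closest known reaction is the [4+3] cycloaddition of furan with α‑alkoxy siloxyallyl cations made in the same way from silyl enol ethers of α‑keto acetals; 6 is the member of that class with a second alkoxy group at the other terminus. The one event closes the seven‑membered carbocycle C9–C10–C11–C12–C13–C14–C8 and with it the oxane ring O–C9–C10–C11–C12–C13 (numbering of 24), the mode of closure being the [4+3] cycloaddition through a compact, boat‑like transition state. C9 and C13 are set cis because both bonds form on one face of the planar furan; C10 and C12 carry their benzyloxy groups cis to the C8=C14 bridge because both alkoxy groups are syn to the central oxygen in the W cation and the compact transition state places them equatorial, and any axial epimer should be equilibrated to the diequatorial ketone by the amine, so that one meso compound results. The step needs cycloaddition to win over electrophilic substitution at C2 of furan and needs the all‑cis diastereomer; the first is secured by the built‑in enol silane nucleophile, low temperature and excess furan, the second by the W geometry of 6 and the preference for equatorial α‑alkoxy groups.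

Step 4
Reactants: 7 meso‑(1R,2S,4R,5S)‑2,4‑bis(benzyloxy)‑8‑oxabicyclo[3.2.1]oct‑6‑en‑3‑one
Product: 8 meso‑2,4‑bis(benzyloxy)‑8‑oxabicyclo[3.2.1]oct‑6‑en‑3‑ol (hydroxyl and both benzyloxy groups cis to the C6=C7 bridge)
Conditions: NaBH4, MeOH, 0 °C
Reagents that add atoms: none
Why: hydride reduction of the ketone should occur from the open face of the oxygen bridge to give the all‑cis alcohol; the configuration at this carbon (C11) is irrelevant because the oxygen is removed in step 6.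

Step 5
Reactants: 8 meso‑2,4‑bis(benzyloxy)‑8‑oxabicyclo[3.2.1]oct‑6‑en‑3‑ol
Product: 9 O‑[meso‑2,4‑bis(benzyloxy)‑8‑oxabicyclo[3.2.1]oct‑6‑en‑3‑yl] 1H‑imidazole‑1‑carbothioate
Conditions: 1,1′‑thiocarbonyldiimidazole, DMAP (cat.), toluene, 80 °C
Reagents that add atoms: 1,1′‑thiocarbonyldiimidazole, S=C(n1ccnc1)n1ccnc1
Why: thioacylation of the alcohol (first half of the Barton–McCombie deoxygenation) needs no strong base and tolerates the flanking benzyl ethers.

Step 6
Reactants: 9 O‑[meso‑2,4‑bis(benzyloxy)‑8‑oxabicyclo[3.2.1]oct‑6‑en‑3‑yl] 1H‑imidazole‑1‑carbothioate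
Product: 10 meso‑(1R,2R,4S,5S)‑2,4‑bis(benzyloxy)‑8‑oxabicyclo[3.2.1]oct‑6‑ene
Conditions: Bu3SnH, AIBN (cat.), toluene, 100 °C
Reagents that add atoms: none
Why: Barton–McCombie radical deoxygenation, in which the secondary C11 radical abstracts hydrogen from the stannane and β‑benzyloxy groups do not fragment, so C11 becomes the CH2 of the target and the meso symmetry is kept.

Step 7
Reactants: 11 (S)‑2‑ethenyloxirane
Product: 12 (3R)‑hex‑1‑en‑5‑yn‑3‑ol
Conditions: LiC≡CH·H2NCH2CH2NH2, DMSO, 10 °C → rt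
Reagents that add atoms: lithium acetylide (ethylenediamine complex), [Li]C#C
Why: SN2 alkynylation of the epoxide at its CH2 carbon leaves the stereocenter untouched, so the (S)‑epoxide gives the (R)‑carbinol that becomes C6.

Step 8
Reactants: 12 (3R)‑hex‑1‑en‑5‑yn‑3‑ol
Product: 14 (3R,5E)‑8‑[tri(propan‑2‑yl)silyl]octa‑1,5‑dien‑7‑yn‑3‑ol, via O‑zirconated (E)‑alkenylzirconocene chloride 13 (not isolated)
Conditions: Cp2Zr(H)Cl (2.2 equiv), THF, rt; then ZnCl2, Pd(PPh3)4 (5 mol%), BrC≡CSi(i‑Pr)3, rt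
Reagents that add atoms: chlorobis(cyclopentadienyl)hydridozirconium, [H][Zr](Cl)(C1C=CC=C1)C1C=CC=C1 (zirconium of 13 only); (bromoethynyl)tri(propan‑2‑yl)silane, BrC#C[Si](C(C)C)(C(C)C)C(C)C
Why: hydrozirconation adds Zr–H syn and anti‑Markovnikov to the terminal alkyne (faster than to the alkene), and zinc transmetalation with Negishi coupling to the bromoalkyne gives the E enyne with retention of geometry.

Step 9
Reactants: 14 (3R,5E)‑8‑[tri(propan‑2‑yl)silyl]octa‑1,5‑dien‑7‑yn‑3‑ol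
Product: 15 (2R)‑1‑{(2R,3R)‑3‑[(triisopropylsilyl)ethynyl]oxiran‑2‑yl}but‑3‑en‑2‑ol
Conditions: D‑fructose‑derived Shi ketone (0.3 equiv), KHSO5 (Oxone), K2CO3, Bu4NHSO4 (cat.), MeCN/(MeO)2CH2/aq. Na2B4O7–EDTA, 0 °C
Reagents that add atoms: potassium peroxymonosulfate, [K+].[O-]S(=O)(=O)OO
Why: Shi epoxidation, in which the chiral dioxirane epoxidizes the trans enyne alkene through the spiro transition state under catalyst control to the (R,R)‑epoxide (future C3 and C4), while the monosubstituted vinyl group is too slow to compete.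

Step 10
Reactants: 15 (2R)‑1‑{(2R,3R)‑3‑[(triisopropylsilyl)ethynyl]oxiran‑2‑yl}but‑3‑en‑2‑ol
Product: 16 (2S,3R,5R)‑5‑ethenyl‑2‑[(triisopropylsilyl)ethynyl]oxolan‑3‑ol
Conditions: camphorsulfonic acid (10 mol%), CH2Cl2, 0 °C → rt
Reagents that add atoms: none
Why: acid‑catalyzed intramolecular epoxide opening, in which the C6 hydroxyl attacks the alkynyl‑activated carbon C3 in the 5‑endo mode (the only alternative is a 4‑exo oxetane closure) with inversion at C3 and retention at C4, giving the 2,5‑trans oxolane with the C4 hydroxyl cis to the vinyl group.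

Step 11
Reactants: 10 meso‑(1R,2R,4S,5S)‑2,4‑bis(benzyloxy)‑8‑oxabicyclo[3.2.1]oct‑6‑ene; 16 (2S,3R,5R)‑5‑ethenyl‑2‑[(triisopropylsilyl)ethynyl]oxolan‑3‑ol
Product: 17 (2S,3R,5R)‑5‑{(E)‑2‑[(2S,3S,5R,6R)‑3,5‑bis(benzyloxy)‑6‑ethenyloxan‑2‑yl]ethenyl}‑2‑[(triisopropylsilyl)ethynyl]oxolan‑3‑ol
Conditions: RuCl2(=CHPh)(PCy3)[trans‑1,3‑bis(2‑isopropylphenyl)‑4,5‑diphenylimidazolidin‑2‑ylidene] (5 mol%, enantiomer chosen for the configuration of 17), 16 (2.5 equiv), CH2Cl2, 40 °C
Reagents that add atoms: none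
Why: asymmetric ring‑opening cross‑metathesis, in which the ruthenium alkylidene from 16 adds to the strained C8=C14 bond from the face of the oxygen bridge, ring opening releases the strain and a second molecule of 16 caps the other terminus as the vinyl group (C14=C15), the chiral carbene ligand choosing between the enantiotopic alkene carbons and the two branched allylic carbons favouring the E alkene; because 16 is enantiopure, any mis‑selection would appear as a separable diastereomer and not as loss of enantiomeric purity.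

Step 12
Reactants: 17 (2S,3R,5R)‑5‑{(E)‑2‑[(2S,3S,5R,6R)‑3,5‑bis(benzyloxy)‑6‑ethenyloxan‑2‑yl]ethenyl}‑2‑[(triisopropylsilyl)ethynyl]oxolan‑3‑ol
Product: 18 (2S,3R,5R)‑5‑{(E)‑2‑[(2S,3S,5R,6R)‑3,5‑bis(benzyloxy)‑6‑ethyloxan‑2‑yl]ethenyl}‑2‑[(triisopropylsilyl)ethynyl]oxolan‑3‑ol
Conditions: 2‑O2NC6H4SO2NHNH2, Et3N, CH2Cl2, rt
Reagents that add atoms: none
Why: diimide reduction is a concerted syn hydrogen transfer that is much faster for a monosubstituted alkene than for the trans C7=C8 alkene flanked by two branched carbons or for the silyl‑capped alkyne, so only the vinyl group should become the ethyl group.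

Step 13
Reactants: 18 (2S,3R,5R)‑5‑{(E)‑2‑[(2S,3S,5R,6R)‑3,5‑bis(benzyloxy)‑6‑ethyloxan‑2‑yl]ethenyl}‑2‑[(triisopropylsilyl)ethynyl]oxolan‑3‑ol
Product: 20 10,12‑di‑O‑benzyl‑1‑(triisopropylsilyl)‑3,6:4,7:9,13‑triepoxypentadec‑1‑yne‑8,10,12‑triol (3S,4R,6R,7R; C9, C13 arranged as in 24; oxygens at C8, C10, C12 opposite in configuration to the bromides of 24), via trans‑7,8‑epoxide 19 (not isolated)
Conditions: D‑fructose‑derived Shi ketone (0.5 equiv), KHSO5 (Oxone), K2CO3, Bu4NHSO4 (cat.), MeCN/(MeO)2CH2/aq. Na2B4O7–EDTA, 0 °C; then camphorsulfonic acid (cat.), CH2Cl2, 0 °C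
Reagents that add atoms: potassium peroxymonosulfate, [K+].[O-]S(=O)(=O)OO
Why: Shi epoxidation with the same ketone should deliver oxygen to the C7=C8 face of the (R,R)‑type epoxide (reagent control), and the C4 hydroxyl, held cis to the C6–C7 bond on the oxolane, then opens the epoxide at C7 in the 5‑exo mode with inversion (epoxide‑opening etherification), which sets C7 (R), places the C8 chain endo on the new 2,5‑dioxabicyclo[2.2.1]heptane and leaves the C8 alcohol epimeric to the final bromide.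

Step 14
Reactants: 20 10,12‑di‑O‑benzyl‑1‑(triisopropylsilyl)‑3,6:4,7:9,13‑triepoxypentadec‑1‑yne‑8,10,12‑triol
Product: 21 1‑(triisopropylsilyl)‑3,6:4,7:9,13‑triepoxypentadec‑1‑yne‑8,10,12‑triol (hydroxyls at C8, C10, C12 opposite in configuration to the bromides of 24)
Conditions: BCl3, C6HMe5, CH2Cl2, −78 °C; MeOH quench
Reagents that add atoms: none
Why: Lewis‑acid debenzylation with a cation scavenger at low temperature should cleave the two benzyl ethers without touching the alkyne, the silyl group or the bridged ethers, since the same 2,5‑dioxabicyclo[2.2.1]heptane survives these conditions in bridged nucleosides.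

Step 15
Reactants: 21 1‑(triisopropylsilyl)‑3,6:4,7:9,13‑triepoxypentadec‑1‑yne‑8,10,12‑triol
Product: 23 [(3S,4R,6R,7S,8R,9R,10R,12S,13R)‑8,10,12‑tribromo‑3,6:4,7:9,13‑triepoxypentadec‑1‑yn‑1‑yl]tri(propan‑2‑yl)silane, via tris(triflate) 22 (not isolated)
Conditions: Tf2O, 2,6‑lutidine, CH2Cl2, −40 °C; then Bu4NBr, toluene, −40 → 20 °C
Reagents that add atoms: trifluoromethanesulfonic anhydride, O=S(=O)(OS(=O)(=O)C(F)(F)F)C(F)(F)F (triflyl groups of 22 only); tetrabutylammonium bromide, CCCC[N+](CCCC)(CCCC)CCCC.[Br-]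
Why: triflation and SN2 displacement by bromide, in which the C10 and C12 triflates are axial (C9 and C13 substituents equatorial) so that bromide enters equatorially with inversion, the gauche ring oxygen cannot participate and the all‑equatorial ring results, while the C8 triflate is displaced with inversion in the same way, setting all three C–Br centres (8R,10R,12S).

Step 16
Reactants: 23 [(3S,4R,6R,7S,8R,9R,10R,12S,13R)‑8,10,12‑tribromo‑3,6:4,7:9,13‑triepoxypentadec‑1‑yn‑1‑yl]tri(propan‑2‑yl)silane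
Product: 24 (3S,4R,6R,7S,8R,9R,10R,12S,13R)‑8,10,12‑tribromo‑3,6:4,7:9,13‑triepoxypentadec‑1‑yne (CNP0139964.2)
Conditions: Bu4NF, AcOH, THF, 0 °C → rt
Reagents that add atoms: none
Why: fluoride‑induced protodesilylation of the silylalkyne, buffered with acetic acid, should free the terminal alkyne without base‑induced elimination of the secondary bromides.

**Compound list**

1 | 1,3‑bis(benzyloxy)propan‑2‑one | O=C(COCc1ccccc1)COCc1ccccc1 | starting material
2 | 1‑chloro‑1,3‑bis(benzyloxy)propan‑2‑one (racemic) | O=C(COCc1ccccc1)C(Cl)OCc1ccccc1 | intermediate (not isolated)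
3 | 1,1,3‑tris(benzyloxy)propan‑2‑one | O=C(COCc1ccccc1)C(OCc1ccccc1)OCc1ccccc1 | intermediate
4 | (Z)‑{[1,3,3‑tris(benzyloxy)prop‑1‑en‑2‑yl]oxy}triethylsilane | CC[Si](CC)(CC)O/C(=C\OCc1ccccc1)C(OCc1ccccc1)OCc1ccccc1 | intermediate
5 | furan | c1ccoc1 | starting material
6 | 1,3‑bis(benzyloxy)‑2‑(triethylsilyloxy)allyl cation, W form, triflate salt | CC[Si](CC)(CC)O/C(=C\OCc1ccccc1)/C=[O+]/Cc1ccccc1.[O-]S(=O)(=O)C(F)(F)F | intermediate (not isolated)
7 | meso‑(1R,2S,4R,5S)‑2,4‑bis(benzyloxy)‑8‑oxabicyclo[3.2.1]oct‑6‑en‑3‑one | O=C1[C@H](OCc2ccccc2)[C@@H]2C=C[C@@H](O2)[C@@H]1OCc1ccccc1 | intermediate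
8 | meso‑2,4‑bis(benzyloxy)‑8‑oxabicyclo[3.2.1]oct‑6‑en‑3‑ol, all three oxygen substituents cis to the C6=C7 bridge | O[C@@H]1[C@H](OCc2ccccc2)[C@@H]2C=C[C@@H](O2)[C@@H]1OCc1ccccc1 | intermediate
9 | O‑[meso‑2,4‑bis(benzyloxy)‑8‑oxabicyclo[3.2.1]oct‑6‑en‑3‑yl] 1H‑imidazole‑1‑carbothioate | S=C(O[C@@H]1[C@H](OCc2ccccc2)[C@@H]2C=C[C@@H](O2)[C@@H]1OCc1ccccc1)n1ccnc1 | intermediate
10 | meso‑(1R,2R,4S,5S)‑2,4‑bis(benzyloxy)‑8‑oxabicyclo[3.2.1]oct‑6‑ene | C1[C@H](OCc2ccccc2)[C@@H]2C=C[C@@H](O2)[C@@H]1OCc1ccccc1 | intermediate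
11 | (S)‑2‑ethenyloxirane | C=C[C@H]1CO1 | starting material
12 | (3R)‑hex‑1‑en‑5‑yn‑3‑ol | C=C[C@H](O)CC#C | intermediate
13 | O‑zirconated (E)‑alkenylzirconocene chloride from 12 | C=C[C@H](O[Zr](Cl)(C1C=CC=C1)C1C=CC=C1)C/C=C/[Zr](Cl)(C1C=CC=C1)C1C=CC=C1 | intermediate (not isolated)
14 | (3R,5E)‑8‑[tri(propan‑2‑yl)silyl]octa‑1,5‑dien‑7‑yn‑3‑ol | C=C[C@H](O)C/C=C/C#C[Si](C(C)C)(C(C)C)C(C)C | intermediate
15 | (2R)‑1‑{(2R,3R)‑3‑[(triisopropylsilyl)ethynyl]oxiran‑2‑yl}but‑3‑en‑2‑ol | C=C[C@H](O)C[C@H]1O[C@@H]1C#C[Si](C(C)C)(C(C)C)C(C)C | intermediate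
16 | (2S,3R,5R)‑5‑ethenyl‑2‑[(triisopropylsilyl)ethynyl]oxolan‑3‑ol | CC(C)[Si](C(C)C)(C(C)C)C#C[C@@H]1O[C@@H](C=C)C[C@H]1O | intermediate
17 | (2S,3R,5R)‑5‑{(E)‑2‑[(2S,3S,5R,6R)‑3,5‑bis(benzyloxy)‑6‑ethenyloxan‑2‑yl]ethenyl}‑2‑[(triisopropylsilyl)ethynyl]oxolan‑3‑ol | CC(C)[Si](C(C)C)(C(C)C)C#C[C@@H]1O[C@@H](/C=C/[C@@H]2O[C@H](C=C)[C@H](OCc3ccccc3)C[C@@H]2OCc2ccccc2)C[C@H]1O | intermediate
18 | (2S,3R,5R)‑5‑{(E)‑2‑[(2S,3S,5R,6R)‑3,5‑bis(benzyloxy)‑6‑ethyloxan‑2‑yl]ethenyl}‑2‑[(triisopropylsilyl)ethynyl]oxolan‑3‑ol | CC(C)[Si](C(C)C)(C(C)C)C#C[C@@H]1O[C@@H](/C=C/[C@@H]2O[C@H](CC)[C@H](OCc3ccccc3)C[C@@H]2OCc2ccccc2)C[C@H]1O | intermediate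
19 | trans‑7,8‑epoxide of 18 (same facial sense as the epoxide of 15) | CC(C)[Si](C(C)C)(C(C)C)C#C[C@@H]1O[C@@H]([C@H]2O[C@@H]2[C@@H]2O[C@H](CC)[C@H](OCc3ccccc3)C[C@@H]2OCc2ccccc2)C[C@H]1O | intermediate (not isolated)
20 | 10,12‑di‑O‑benzyl‑1‑(triisopropylsilyl)‑3,6:4,7:9,13‑triepoxypentadec‑1‑yne‑8,10,12‑triol (C8, C10, C12 oxygens inverted relative to the bromides of 24) | CC(C)[Si](C(C)C)(C(C)C)C#C[C@@H]1O[C@@H]2C[C@H]1O[C@@H]2[C@H](O)[C@@H]1O[C@H](CC)[C@H](OCc2ccccc2)C[C@@H]1OCc1ccccc1 | intermediate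
21 | 1‑(triisopropylsilyl)‑3,6:4,7:9,13‑triepoxypentadec‑1‑yne‑8,10,12‑triol (same configuration as 20) | CC(C)[Si](C(C)C)(C(C)C)C#C[C@@H]1O[C@@H]2C[C@H]1O[C@@H]2[C@H](O)[C@@H]1O[C@H](CC)[C@H](O)C[C@@H]1O | intermediate
22 | tris(trifluoromethanesulfonate) of 21 | CC(C)[Si](C(C)C)(C(C)C)C#C[C@@H]1O[C@@H]2C[C@H]1O[C@@H]2[C@H](OS(=O)(=O)C(F)(F)F)[C@@H]1O[C@H](CC)[C@H](OS(=O)(=O)C(F)(F)F)C[C@@H]1OS(=O)(=O)C(F)(F)F | intermediate (not isolated)
23 | [(3S,4R,6R,7S,8R,9R,10R,12S,13R)‑8,10,12‑tribromo‑3,6:4,7:9,13‑triepoxypentadec‑1‑yn‑1‑yl]tri(propan‑2‑yl)silane | CC(C)[Si](C(C)C)(C(C)C)C#C[C@@H]1O[C@@H]2C[C@H]1O[C@@H]2[C@@H](Br)[C@@H]1O[C@H](CC)[C@@H](Br)C[C@H]1Br | intermediate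
24 | (3S,4R,6R,7S,8R,9R,10R,12S,13R)‑8,10,12‑tribromo‑3,6:4,7:9,13‑triepoxypentadec‑1‑yne | C#C[C@@H]1O[C@@H]2C[C@H]1O[C@@H]2[C@@H](Br)[C@@H]1O[C@H](CC)[C@@H](Br)C[C@H]1Br | target

**Step count and risks**

Total step count: 16. Longest linear sequence: 12 steps (steps 1–6 and 11–16); the oxolane fragment 16 takes 4 steps (7–10).

Steps most likely to fail:

1. Step 3. The doubly alkoxy‑stabilized cation may be too unreactive toward furan, or the first C–C bond may be followed by proton loss (substitution at C2 of furan) instead of ring closure. Fallback, setting out from 5 and coming back at 7: 1,1‑dimethoxypropan‑2‑one is transacetalized with benzyl alcohol (PPTS, removal of methanol) to 1,1‑bis(benzyloxy)propan‑2‑one F1 and silylated (Et3SiOTf, Et3N) to {[3,3‑bis(benzyloxy)prop‑1‑en‑2‑yl]oxy}triethylsilane F2. Me3SiOTf‑catalyzed [4+3] cycloaddition of F2 with 5, the established mono‑alkoxy case, should give (±)‑2‑(benzyloxy)‑8‑oxabicyclo[3.2.1]oct‑6‑en‑3‑one F3. Kinetic deprotonation on the CH2 side (LDA, −78 °C) and hydroxylation with 2‑(phenylsulfonyl)‑3‑phenyloxaziridine should give (±)‑2‑(benzyloxy)‑4‑hydroxy‑8‑oxabicyclo[3.2.1]oct‑6‑en‑3‑one F4, the hydroxyl expected trans to the benzyloxy group. Acid‑catalyzed benzylation (benzyl 2,2,2‑trichloroacetimidate, cat. TfOH) gives (±)‑trans‑2,4‑bis(benzyloxy)‑8‑oxabicyclo[3.2.1]oct‑6‑en‑3‑one F5, and equilibration with DBU should move the axial benzyloxy group to the equatorial position, which is 7.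

2. Step 11. The catalyst may choose poorly between the two enantiotopic alkene carbons with an aliphatic, already chiral cross partner; E/Z mixtures or ring‑opening oligomerization may also occur. Fallback, setting out from 10 and coming back at 18: desymmetrization is separated from fragment union. Ring‑opening cross‑metathesis of 10 with styrene and the same chiral ruthenium complex (of the handedness appropriate for F6), the partner class for which this desymmetrization of oxabicyclic alkenes is best established, should give (2S,3S,5R,6R)‑3,5‑bis(benzyloxy)‑6‑ethenyl‑2‑[(E)‑2‑phenylethenyl]oxane F6. Diimide reduction as in step 12 gives (2S,3S,5R,6R)‑3,5‑bis(benzyloxy)‑6‑ethyl‑2‑[(E)‑2‑phenylethenyl]oxane F7. Cross‑metathesis of F7 with 16 and the second‑generation Hoveyda–Grubbs catalyst RuCl2(H2IMes)(=CH‑C6H4‑2‑O‑i‑Pr), with loss of styrene and thermodynamic E selectivity, then gives 18.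

3. Step 15. The axial triflates may eliminate, or an ether oxygen next to the C8 triflate may participate, leading to rearrangement or retention. Fallback, setting out from 20 and coming back at 23: the three substitutions are taken apart. The C8 alcohol of 20 is converted alone, through its alkoxyphosphonium salt (CBr4, P(n‑C8H17)3, toluene, 70 °C, inversion) and with the ring oxygens still benzylated, to the (8S)‑8‑bromo‑10,12‑bis(benzyl ether) F8. BCl3/C6HMe5 then gives the (8S)‑8‑bromo‑10,12‑diol F9, and only the two axial ring carbinols pass through the bis(triflate) F10 (Tf2O, 2,6‑lutidine; not isolated) and Bu4NBr to 23.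

**Further compounds**

F1 | step 3 | 1,1‑bis(benzyloxy)propan‑2‑one | CC(=O)C(OCc1ccccc1)OCc1ccccc1
F2 | step 3 | {[3,3‑bis(benzyloxy)prop‑1‑en‑2‑yl]oxy}triethylsilane | C=C(O[Si](CC)(CC)CC)C(OCc1ccccc1)OCc1ccccc1
F3 | step 3 | (±)‑2‑(benzyloxy)‑8‑oxabicyclo[3.2.1]oct‑6‑en‑3‑one, benzyloxy cis to the C6=C7 bridge (one enantiomer drawn) | O=C1C[C@@H]2C=C[C@@H](O2)[C@@H]1OCc1ccccc1
F4 | step 3 | (±)‑2‑(benzyloxy)‑4‑hydroxy‑8‑oxabicyclo[3.2.1]oct‑6‑en‑3‑one, hydroxyl trans to the benzyloxy group (one enantiomer drawn) | O=C1[C@@H](O)[C@@H]2C=C[C@@H](O2)[C@@H]1OCc1ccccc1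
F5 | step 3 | (±)‑trans‑2,4‑bis(benzyloxy)‑8‑oxabicyclo[3.2.1]oct‑6‑en‑3‑one (one enantiomer drawn) | O=C1[C@@H](OCc2ccccc2)[C@@H]2C=C[C@@H](O2)[C@@H]1OCc1ccccc1
F6 | step 11 | (2S,3S,5R,6R)‑3,5‑bis(benzyloxy)‑6‑ethenyl‑2‑[(E)‑2‑phenylethenyl]oxane | c1ccccc1/C=C/[C@@H]1O[C@H](C=C)[C@H](OCc2ccccc2)C[C@@H]1OCc1ccccc1
F7 | step 11 | (2S,3S,5R,6R)‑3,5‑bis(benzyloxy)‑6‑ethyl‑2‑[(E)‑2‑phenylethenyl]oxane | c1ccccc1/C=C/[C@@H]1O[C@H](CC)[C@H](OCc2ccccc2)C[C@@H]1OCc1ccccc1
F8 | step 15 | (8S)‑8‑bromo‑10,12‑di‑O‑benzyl‑1‑(triisopropylsilyl)‑3,6:4,7:9,13‑triepoxypentadec‑1‑yne‑10,12‑diol | CC(C)[Si](C(C)C)(C(C)C)C#C[C@@H]1O[C@@H]2C[C@H]1O[C@@H]2[C@@H](Br)[C@@H]1O[C@H](CC)[C@H](OCc2ccccc2)C[C@@H]1OCc1ccccc1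
F9 | step 15 | (8S)‑8‑bromo‑1‑(triisopropylsilyl)‑3,6:4,7:9,13‑triepoxypentadec‑1‑yne‑10,12‑diol | CC(C)[Si](C(C)C)(C(C)C)C#C[C@@H]1O[C@@H]2C[C@H]1O[C@@H]2[C@@H](Br)[C@@H]1O[C@H](CC)[C@H](O)C[C@@H]1O
F10 | step 15 | bis(trifluoromethanesulfonate) of F9 | CC(C)[Si](C(C)C)(C(C)C)C#C[C@@H]1O[C@@H]2C[C@H]1O[C@@H]2[C@@H](Br)[C@@H]1O[C@H](CC)[C@H](OS(=O)(=O)C(F)(F)F)C[C@@H]1OS(=O)(=O)C(F)(F)F
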